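The rate constants stand for no real mixture; the result is computed.

Hold the two captures of the intermediate against each other.

| setting | Thursday's | Wednesday's | Tuesday's |
|---|---|---|---|
| starting material | 0.063 M | 0.063 M | 0.063 M |
| first nucleophile | 0.0660 M | 0.130 M | 0.260 M |
| second nucleophile | 0.126 M | 0.126 M | 0.126 M |
| protic impurity | 0.0630 M | 0.0630 M | 0.0630 M |
| time | 8.0 min | 8.0 min | 8.0 min |

    first nucleophile → decomposition product (k1 = 1.7 × 10⁻⁵ s⁻¹)
    second nucleophile + intermediate → other capture product (k2 = 580 L mol⁻¹ s⁻¹)
    starting material → intermediate (k3 = 0.025 s⁻¹)
    first nucleophile + intermediate → target (k4 = 770 L mol⁻¹ s⁻¹)
    starting material + protic impurity → quenched substrate (k5 = 0.16 L mol⁻¹ s⁻¹)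

- which of these there is most of at the end, counted by the starting material in it, Thursday's (other capture product / starting material / intermediate / target)
- which of these there is most of at the end, counted by the starting material in it, Wednesday's (other capture product / starting material / intermediate / target)
- which of these there is most of at the end, counted by the starting material in it, Tuesday's (other capture product / starting material / intermediate / target)
- how much there is at the end of the one of these that leads, in percent of the starting material charged: Thursday's
- how much there is at the end of the one of these that leads, in percent of the starting material charged: Wednesday's
- how much there is at the end of the one of these that leads, in percent of the starting material charged: Tuesday's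

We take the constant of capture by first nucleophile over that of capture by second nucleophile as the selectivity factor, S = 1.33. Target and other capture product form at the ratio S[first nucleophile]/[second nucleophile]. The leader therefore changes when this ratio, averaged over the run, crosses one. We turn the question round: can consumption carry a flask across? At the charge the ratio is 0.695 on Thursday's, 1.37 on Wednesday's and 2.74 on Tuesday's. Thursday's stands nearer to one, 0.305 below it against 0.370 above it for Wednesday's. But Wednesday's is the flask to test, for it lies above one and lower than Tuesday's, and consumption may lower the ratio.

First we need the amount captured. Starting material has a half-life of 0.46 min by its step to the intermediate, far shorter than the 8.0 min allowed. At the charge, 71.3% of it goes that way. Put that first answer back: protic impurity, charged equally, ends at the same 71.3%, so its mean is 85.6% of charge. The share then rises to 74.3%, which is 0.0468 M captured.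

Now go round once on the ratio, taking each nucleophile at its mean after that consumption. Wednesday's falls to 1.33, which is still above one. Thursday's becomes 0.667 and Tuesday's 2.69. We commit to other capture product at 44.6% on Thursday's, and target at 42.5% on Wednesday's and 54.2% on Tuesday's.

The forecast gives other capture product at 44.5% on Thursday's, target at 42.4% on Wednesday's and target at 54.1% on Tuesday's. Of the intermediate it says “so it stays at steady state and ends near zero”. Our figures differ from the forecast's by 0.100 percentage points on Thursday's, 0.100 points on Wednesday's and 0.1 points on Tuesday's.

Thursday's flask gives other capture product at 44.4%. Wednesday's flask gives target at 42.4%. Tuesday's flask gives target at 54.1%. These are the leaders forecast. Wednesday's ends with 79% of its first nucleophile and 84% of its second. With S, those readings give a closing ratio of 1.28 on Wednesday's, still above one.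

For the forecast's leader to be wrong, the ratio must cross one. A neighbour of Tuesday's charged with 0.065 M of first nucleophile starts at 0.685, and the same round gives 0.657, so target 29.5% and other capture product 44.8%. The run of that neighbour ends with 44.7% of other capture product against 29.4% of target.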